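**Retrosynthetic overview**
- Ring C is a 4-pyranone fused to ring A. Its one-carbon unit C4(=O) bridges arene carbon C4a and the C3=C2 pair, and its oxygen O1 sits on C8a, next to C4a. Cutting C4a–C4, C4–C3 and O1–C2 leaves a 2-iodophenol (ring A), CO (C4) and a terminal arylalkyne (C3, C2, ring B).
- Rings A and B are bought as arenes, and ring C is the only ring built (step 9). The C3 hydroxyl follows by C3 lithiation and borate oxidation, and one acid step removes all MOM groups.
- Ring A: the C8 1,1-dimethylallyl group comes from an aromatic Claisen shift in the symmetric prenyl ether of bis-MOM phloroglucinol. This shift also makes O1 the only unprotected oxygen. Trapped as its acetate, O1 lets the two MOM ethers steer iodine to C4a.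
- Ring B and alkyne: 4-iodophenol is MOM-protected, coupled with trimethylsilylacetylene (Sonogashira) and desilylated.

Key step: step 9

Remark on the chemistry: flavone numbering (O1, C2, C3, C4, C4a, C5–C8, C8a) is applied to the ring A atoms already in the monocyclic intermediates. MOM = methoxymethyl.

**Step 1**
Reactants: 1 phloroglucinol (benzene-1,3,5-triol)
Product: 2 3,5-bis(methoxymethoxy)phenol
Conditions: MOMCl (2.0 equiv), K2CO3 (2.2 equiv), acetone, 0 °C to rt; chromatography
Reagents that add atoms: chloromethyl methyl ether (MOMCl), COCCl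
Why: Williamson-type O-alkylation by a hard electrophile; the threefold symmetry of 1 allows only one bis-ether, and the mono- and tris-ethers of the stoichiometry-limited mixture are removed by chromatography.

**Step 2**
Reactants: 2 3,5-bis(methoxymethoxy)phenol; 3 prenyl bromide (1-bromo-3-methylbut-2-ene)
Product: 4 1,3-bis(methoxymethoxy)-5-[(3-methylbut-2-en-1-yl)oxy]benzene
Conditions: K2CO3, acetone, reflux
Reagents that add atoms: none
Why: Williamson ether synthesis (SN2 at the primary allylic bromide) on the single free phenol, under conditions that favour O- over C-alkylation.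

**Step 3**
Reactants: 4 1,3-bis(methoxymethoxy)-5-[(3-methylbut-2-en-1-yl)oxy]benzene
Product: 7 3,5-bis(methoxymethoxy)-2-(2-methylbut-3-en-2-yl)phenyl acetate, via ortho-dienone 5 (not isolated), via free phenol 6 (not isolated)
Conditions: Ac2O (3 equiv), NaOAc (1 equiv), PhNEt2, 180 °C, sealed tube, Ar
Reagents that add atoms: acetic anhydride, CC(=O)OC(C)=O
Why: Aromatic Claisen rearrangement ([3,3] shift with allyl inversion) places the 1,1-dimethylallyl group on either of two equivalent ortho carbons, the amine solvent tautomerises 5 to 6, and acetylation in the flask takes 6 out of the phenol–dienone equilibrium, so neither an onward Cope shift to the para carbon nor the abnormal Claisen pathway should drain it.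

**Step 4**
Reactants: 7 3,5-bis(methoxymethoxy)-2-(2-methylbut-3-en-2-yl)phenyl acetate
Product: 8 2-iodo-3,5-bis(methoxymethoxy)-6-(2-methylbut-3-en-2-yl)phenyl acetate
Conditions: NIS (1.05 equiv), MeCN, 0 °C to rt, dark
Reagents that add atoms: N-iodosuccinimide (NIS), O=C1CCC(=O)N1I
Why: Electrophilic aromatic iodination; with O1 masked as a weakly donating acetate the two MOM ethers direct, as in any resorcinol diether, to the carbon ortho to one and para to the other (future C4a) and not to the carbon between them (C6), the arene is far more nucleophilic than the monosubstituted alkene, and no free hydroxyl is present for iodoetherification.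

**Step 5**
Reactants: 8 2-iodo-3,5-bis(methoxymethoxy)-6-(2-methylbut-3-en-2-yl)phenyl acetate
Product: 9 2-iodo-3,5-bis(methoxymethoxy)-6-(2-methylbut-3-en-2-yl)phenol
Conditions: K2CO3 (0.3 equiv), MeOH, 0 °C to rt
Reagents that add atoms: none
Why: Base-catalysed methanolysis (transesterification) of the aryl acetate leaves the MOM acetals, the aryl iodide and the alkene untouched and frees the only hydroxyl of the ring, the one ortho to iodine.

**Step 6**
Reactants: 10 4-iodophenol
Product: 11 1-iodo-4-(methoxymethoxy)benzene
Conditions: MOMCl (1.2 equiv), K2CO3, acetone, 0 °C to rt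
Reagents that add atoms: chloromethyl methyl ether (MOMCl), COCCl
Why: Williamson-type O-alkylation of a simple phenol.

**Step 7**
Reactants: 11 1-iodo-4-(methoxymethoxy)benzene; 12 trimethylsilylacetylene
Product: 13 {[4-(methoxymethoxy)phenyl]ethynyl}trimethylsilane
Conditions: PdCl2(PPh3)2 (2 mol %), CuI (4 mol %), Et3N, THF, rt
Reagents that add atoms: none
Why: Sonogashira coupling of an unhindered aryl iodide with a terminal alkyne whose other end is blocked by silicon.

**Step 8**
Reactants: 13 {[4-(methoxymethoxy)phenyl]ethynyl}trimethylsilane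
Product: 14 1-ethynyl-4-(methoxymethoxy)benzene
Conditions: K2CO3 (0.1 equiv), MeOH, rt
Reagents that add atoms: none
Why: Methoxide-catalysed protiodesilylation of an alkynylsilane, to which the MOM ether is inert.

**Step 9**
Reactants: 9 2-iodo-3,5-bis(methoxymethoxy)-6-(2-methylbut-3-en-2-yl)phenol; 14 1-ethynyl-4-(methoxymethoxy)benzene; 15 carbon monoxide
Product: 18 5,7-bis(methoxymethoxy)-2-[4-(methoxymethoxy)phenyl]-8-(2-methylbut-3-en-2-yl)-4H-chromen-4-one, via ynone 16 (not isolated), via enaminone 17 (not isolated)
Conditions: PdCl2(PPh3)2 (5 mol %), CO (20 atm), 14 (1.5 equiv), Et2NH, 100 °C, autoclave, no copper salt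
Reagents that add atoms: diethylamine, CCNCC (held only in intermediate 17 and released again on ring closure)
Why: The cycle starts when PdCl2(PPh3)2 is reduced in the amine/CO medium to zerovalent palladium, which adds oxidatively to the C4a–I bond of 9; CO then migrates into the aryl–metal bond (C4a–C4), the resulting aroyl species of divalent palladium takes up the deprotonated alkyne 14, and reductive elimination releases ynone 16 (C4–C3). The solvent amine adds in conjugate fashion at C2 to give enaminone 17, whose amino group is then exchanged for the C8a oxygen (O1–C2), so ring C closes in the 6-endo mode, while the 5-exo attack at C3 that would lead to the aurone skeleton is not open to an enaminone. The closest known reaction type is the palladium-catalysed carbonylative Sonogashira annulation of 2-iodophenols with terminal arylacetylenes in a secondary amine, an established flavone synthesis. No stereocentre is formed. Regiochemistry needs no control here because 9 holds a single free hydroxyl, the one between C4a–I and C8, while O5 and O7 are MOM ethers, so the side chain must end up on C8. Carbonylation has to outrun direct alkynylation, amide formation with the solvent and Heck reaction: copper is left out and CO is kept under pressure, the electron-rich aryl–palladium bond inserts CO quickly, the doubly ortho-substituted aroyl group is shielded from the bulky amine, and the vinyl group is monosubstituted, attached to a quaternary carbon and meta to the metal, out of intramolecular reach.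

**Step 10**
Reactants: 18 5,7-bis(methoxymethoxy)-2-[4-(methoxymethoxy)phenyl]-8-(2-methylbut-3-en-2-yl)-4H-chromen-4-one
Product: 21 3-hydroxy-5,7-bis(methoxymethoxy)-2-[4-(methoxymethoxy)phenyl]-8-(2-methylbut-3-en-2-yl)-4H-chromen-4-one, via 3-lithioflavone 19 (not isolated), via dimethyl boronate 20 (not isolated)
Conditions: LiN(i-Pr)2 (1.5 equiv), THF, −78 °C; B(OMe)3 (3 equiv), −78 to 0 °C; AcOH, 30% H2O2, 0 °C to rt
Reagents that add atoms: hydrogen peroxide, OO (the C3 oxygen); trimethyl borate, COB(OC)OC (boron and two methoxy groups of 20 only); LiN(i-Pr)2, [Li]N(C(C)C)C(C)C (lithium of 19 only)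
Why: C3 lithiation of a polyalkoxyflavone by a non-nucleophilic amide base, borylation and oxidative 1,2-migration of the boronate is the known lithiation–borate route to flavonols, and acid-buffered H2O2 leaves the isolated vinyl group alone, which a dioxirane or a peracid would not.

**Step 11**
Reactants: 21 3-hydroxy-5,7-bis(methoxymethoxy)-2-[4-(methoxymethoxy)phenyl]-8-(2-methylbut-3-en-2-yl)-4H-chromen-4-one
Product: 22 3,5,7-trihydroxy-2-(4-hydroxyphenyl)-8-(2-methylbut-3-en-2-yl)-4H-chromen-4-one (target, CNP0284048.0)
Conditions: HCl (1.25 M in MeOH), 40 °C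
Reagents that add atoms: none
Why: Acid-catalysed acetal exchange with methanol removes all three MOM groups, and dilute acid at mild temperature should not protonate the monosubstituted alkene, so closure of the 7-hydroxyl onto the side chain is avoided.

**Compound list**

| No. | Name | SMILES | Role |
|---|---|---|---|
| 1 | phloroglucinol | Oc1cc(O)cc(O)c1 | starting material |
| 2 | 3,5-bis(methoxymethoxy)phenol | COCOc1cc(O)cc(OCOC)c1 | intermediate |
| 3 | prenyl bromide (1-bromo-3-methylbut-2-ene) | CC(C)=CCBr | starting material |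
| 4 | 1,3-bis(methoxymethoxy)-5-[(3-methylbut-2-en-1-yl)oxy]benzene | CC(C)=CCOc1cc(OCOC)cc(OCOC)c1 | intermediate |
| 5 | 3,5-bis(methoxymethoxy)-6-(2-methylbut-3-en-2-yl)cyclohexa-2,4-dien-1-one (racemic, transient) | O=C1C=C(OCOC)C=C(OCOC)C1C(C)(C)C=C | intermediate |
| 6 | 3,5-bis(methoxymethoxy)-2-(2-methylbut-3-en-2-yl)phenol | C=CC(C)(C)c1c(O)cc(OCOC)cc1OCOC | intermediate |
| 7 | 3,5-bis(methoxymethoxy)-2-(2-methylbut-3-en-2-yl)phenyl acetate | C=CC(C)(C)c1c(OC(C)=O)cc(OCOC)cc1OCOC | intermediate |
| 8 | 2-iodo-3,5-bis(methoxymethoxy)-6-(2-methylbut-3-en-2-yl)phenyl acetate | C=CC(C)(C)c1c(OC(C)=O)c(I)c(OCOC)cc1OCOC | intermediate |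
| 9 | 2-iodo-3,5-bis(methoxymethoxy)-6-(2-methylbut-3-en-2-yl)phenol | C=CC(C)(C)c1c(O)c(I)c(OCOC)cc1OCOC | intermediate |
| 10 | 4-iodophenol | Oc1ccc(I)cc1 | starting material |
| 11 | 1-iodo-4-(methoxymethoxy)benzene | COCOc1ccc(I)cc1 | intermediate |
| 12 | trimethylsilylacetylene | C#C[Si](C)(C)C | starting material |
| 13 | {[4-(methoxymethoxy)phenyl]ethynyl}trimethylsilane | COCOc1ccc(C#C[Si](C)(C)C)cc1 | intermediate |
| 14 | 1-ethynyl-4-(methoxymethoxy)benzene | C#Cc1ccc(OCOC)cc1 | intermediate |
| 15 | carbon monoxide | [C-]#[O+] | starting material |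
| 16 | 1-[2-hydroxy-4,6-bis(methoxymethoxy)-3-(2-methylbut-3-en-2-yl)phenyl]-3-[4-(methoxymethoxy)phenyl]prop-2-yn-1-one | C=CC(C)(C)c1c(O)c(C(=O)C#Cc2ccc(OCOC)cc2)c(OCOC)cc1OCOC | intermediate |
| 17 | (E)-3-(diethylamino)-1-[2-hydroxy-4,6-bis(methoxymethoxy)-3-(2-methylbut-3-en-2-yl)phenyl]-3-[4-(methoxymethoxy)phenyl]prop-2-en-1-one | C=CC(C)(C)c1c(O)c(C(=O)/C=C(/N(CC)CC)c2ccc(OCOC)cc2)c(OCOC)cc1OCOC | intermediate |
| 18 | 5,7-bis(methoxymethoxy)-2-[4-(methoxymethoxy)phenyl]-8-(2-methylbut-3-en-2-yl)-4H-chromen-4-one | C=CC(C)(C)c1c(OCOC)cc(OCOC)c2c(=O)cc(-c3ccc(OCOC)cc3)oc12 | intermediate |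
| 19 | 3-lithio derivative of 18 | C=CC(C)(C)c1c(OCOC)cc(OCOC)c2c(=O)c([Li])c(-c3ccc(OCOC)cc3)oc12 | intermediate |
| 20 | dimethyl boronate at C3 of 18 | C=CC(C)(C)c1c(OCOC)cc(OCOC)c2c(=O)c(B(OC)OC)c(-c3ccc(OCOC)cc3)oc12 | intermediate |
| 21 | 3-hydroxy-5,7-bis(methoxymethoxy)-2-[4-(methoxymethoxy)phenyl]-8-(2-methylbut-3-en-2-yl)-4H-chromen-4-one | C=CC(C)(C)c1c(OCOC)cc(OCOC)c2c(=O)c(O)c(-c3ccc(OCOC)cc3)oc12 | intermediate |
| 22 | 3,5,7-trihydroxy-2-(4-hydroxyphenyl)-8-(2-methylbut-3-en-2-yl)-4H-chromen-4-one | C=CC(C)(C)c1c(O)cc(O)c2c(=O)c(O)c(-c3ccc(O)cc3)oc12 | target |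

**Step count**
- Total step count: 11.
- Longest linear sequence: 8 steps (1–5 and 9–11, from phloroglucinol 1). Steps 6–8 form the convergent alkyne branch.

**Steps most likely to fail**

1. **Step 9 (key step).**
 - Risk: oxidative addition into the electron-rich C–I bond, which is flanked by two oxygen substituents, may be slow. Reductive loss of iodine, alkynylation without uptake of CO, and capture of the aroyl–palladium species by the amine solvent could then compete.
 - Fallback: a polar, CO-free assembly of the same ynone. It sets out from 9 and 14 and comes back at 16, and from there at 18.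
 - Alkyne 14 is deprotonated with n-BuLi (THF, −78 °C) to lithium [4-(methoxymethoxy)phenyl]acetylide F1. F1 is acylated with N-methoxy-N-methylcarbamoyl chloride to N-methoxy-N-methyl-3-[4-(methoxymethoxy)phenyl]prop-2-ynamide F2.
 - Iodophenol 9 is deprotonated with MeMgCl and subjected to iodine–magnesium exchange with i-PrMgCl·LiCl (THF, −20 °C to rt). This gives the chloromagnesium phenoxide arylmagnesium chloride F3.
 - F3 adds once to F2 and should give, after a mild aqueous quench, ynone 16 as an isolated compound. Et2NH in EtOH at 50 °C then closes ring C to 18 through 17.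

2. **Step 3.**
 - Risk: an onward Cope shift of the side chain to the unsubstituted para carbon, the abnormal Claisen isomerisation, or loss of MOM groups to acetic acid at 180 °C.
 - Fallback: the sigmatropic step is run on a benzoate whose ester-bearing carbon blocks the para position. It sets out from prenyl bromide 3 and comes back at phenol 6.
 - Purchased methyl 2,4,6-trihydroxybenzoate F4 is alkylated at its only non-chelated hydroxyl with 3 (K2CO3, acetone) to methyl 2,6-dihydroxy-4-[(3-methylbut-2-en-1-yl)oxy]benzoate F5.
 - Heating in PhNEt2 (190 °C) moves the side chain to one of two equivalent ortho carbons and gives methyl 2,4,6-trihydroxy-3-(2-methylbut-3-en-2-yl)benzoate F6.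
 - MOMCl (2.2 equiv) with i-Pr2NEt caps the two more accessible hydroxyls and leaves the chelated, hindered one free. The product is methyl 2-hydroxy-4,6-bis(methoxymethoxy)-3-(2-methylbut-3-en-2-yl)benzoate F7.
 - KOH in aqueous EtOH at reflux gives 2-hydroxy-4,6-bis(methoxymethoxy)-3-(2-methylbut-3-en-2-yl)benzoic acid F8. F8 should lose CO2 on gentle warming at pH 5 to give 6.
 - Ac2O and pyridine at rt then convert 6 into 7.

3. **Step 10.**
 - Risk: competing deprotonation at C6 between the two MOM ethers, addition of the amide or of the lithiated flavone to the pyranone, or incomplete capture by the borate.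
 - Fallback: oxidation through a conjugate-addition enolate in place of C–H lithiation. It sets out from 18 and comes back at target 22.
 - With PhI(OAc)2 and KOH in MeOH (0 °C to rt), methoxide adds at C2 and the resulting enolate is hydroxylated at C3 by the iodane. The carbonyl ends as its dimethyl acetal. This is the known hypervalent-iodine α-hydroxylation of enolisable ketones, also applied to flavones.
 - The product is 2,4,4-trimethoxy-5,7-bis(methoxymethoxy)-2-[4-(methoxymethoxy)phenyl]-8-(2-methylbut-3-en-2-yl)chroman-3-ol F9.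
 - HCl in MeOH with a little water (40 °C) then eliminates methanol across C2–C3, unmasks C4=O and removes the three MOM groups in the same operation to give 22.

**Further compounds**
F1 | step 9 | lithium [4-(methoxymethoxy)phenyl]acetylide | [Li]C#Cc1ccc(OCOC)cc1
F2 | step 9 | N-methoxy-N-methyl-3-[4-(methoxymethoxy)phenyl]prop-2-ynamide | CON(C)C(=O)C#Cc1ccc(OCOC)cc1
F3 | step 9 | chloromagnesium 2-(chloromagnesio)-3,5-bis(methoxymethoxy)-6-(2-methylbut-3-en-2-yl)phenoxide | C=CC(C)(C)c1c(O[Mg]Cl)c([Mg]Cl)c(OCOC)cc1OCOC
F4 | step 3 | methyl 2,4,6-trihydroxybenzoate (purchased) | COC(=O)c1c(O)cc(O)cc1O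
F5 | step 3 | methyl 2,6-dihydroxy-4-[(3-methylbut-2-en-1-yl)oxy]benzoate | COC(=O)c1c(O)cc(OCC=C(C)C)cc1O
F6 | step 3 | methyl 2,4,6-trihydroxy-3-(2-methylbut-3-en-2-yl)benzoate | COC(=O)c1c(O)cc(O)c(C(C)(C)C=C)c1O
F7 | step 3 | methyl 2-hydroxy-4,6-bis(methoxymethoxy)-3-(2-methylbut-3-en-2-yl)benzoate | COC(=O)c1c(OCOC)cc(OCOC)c(C(C)(C)C=C)c1O
F8 | step 3 | 2-hydroxy-4,6-bis(methoxymethoxy)-3-(2-methylbut-3-en-2-yl)benzoic acid | O=C(O)c1c(OCOC)cc(OCOC)c(C(C)(C)C=C)c1O
F9 | step 10 | 2,4,4-trimethoxy-5,7-bis(methoxymethoxy)-2-[4-(methoxymethoxy)phenyl]-8-(2-methylbut-3-en-2-yl)chroman-3-ol (diastereomer mixture, both centres are erased in the next operation) | C=CC(C)(C)c1c(OCOC)cc(OCOC)c2c1OC(OC)(c1ccc(OCOC)cc1)C(O)C2(OC)OC
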